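**Plan**
- Retrosynthesis: N–CH3 and O–Si are removed last. Ring C is cut at O1–C2 and C3–C4 (acetophenone enolate plus a salicylate ester). Ring A is cut at C8–C8a, C7–C6 and C8a–C4a, giving a piperidinyl siloxyalkyne and a diazo enone.
- Enabling feature: in ring A, C8 (piperidine-bearing) lies between the oxygenated carbons C7 and C8a, with C5–OMe and the acyl-bearing C4a beside them. A vinylketene–siloxyalkyne benzannulation gives this pattern, with the alkyne substituent between OH and OSi.
- Forward order: Boc-D-pipecolic acid → siloxyalkyne; alkyne diester → diazo enone; ring A by benzannulation; ring C by Claisen condensation and cyclodehydration; then N-methylation and desilylation.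
- Stereochemistry: the only stereocentre, (R) at piperidine C2, is bought with Boc-D-pipecolic acid and only carried along (retentive 1,2-shift in the homologation, neutral key step).

Key step: step 7

Remark on the chemistry: kinetic anti addition of methanol to the alkyne diester is assumed to give mainly the Z enol ether (ester groups trans); any E isomer is removed at that stage. Flavone numbering (O1, C2 … C8a) is used for ring positions.

**Step 1**
Reactants: 1 (R)-1-(tert-butoxycarbonyl)piperidine-2-carboxylic acid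
Product: 2 1-tert-butyl 2-methyl (R)-piperidine-1,2-dicarboxylate
Conditions: MeI, K2CO3, N,N-dimethylformamide, rt
Reagents that add atoms: iodomethane, CI
Why: Carboxylate O-alkylation (SN2 on MeI) under weakly basic conditions should esterify the acid without touching the α-stereocentre of the carbamate-protected amino acid.

**Step 2**
Reactants: 2 1-tert-butyl 2-methyl (R)-piperidine-1,2-dicarboxylate
Product: 5 tert-butyl (R)-2-{[tri(propan-2-yl)silyl]oxyethynyl}piperidine-1-carboxylate, via dibromo enolate 3 (not isolated), via lithium ynolate 4 (not isolated)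
Conditions: CH2Br2, lithium 2,2,6,6-tetramethylpiperidide, THF, −78 °C; LiN(SiMe3)2; s-BuLi, −78 °C → rt; then (i-Pr)3SiCl, −78 °C → rt
Reagents that add atoms: dibromomethane, BrCBr; chlorotri(propan-2-yl)silane, CC(C)[Si](Cl)(C(C)C)C(C)C
Why: Kowalski ester homologation, in which LiCHBr2 adds to the ester, the dibromomethyl ketone is held as enolate 3 (shielding the α-hydrogen from base), bromine–lithium exchange triggers a carbenoid rearrangement with retentive migration of the piperidin-2-yl group to ynolate 4, and the bulky chlorosilane silylates 4 on oxygen.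

**Step 3**
Reactants: 6 dimethyl but-2-ynedioate
Product: 7 dimethyl (Z)-2-methoxybut-2-enedioate
Conditions: MeOH (1 equiv), 1,4-diazabicyclo[2.2.2]octane (cat.), CH2Cl2, 0 °C
Reagents that add atoms: methanol, CO
Why: Amine-catalysed oxa-Michael addition of methanol to the ynoate with kinetic anti protonation of the allenolate should give the enol ether with the two esters trans, and chromatography removes any E isomer.

**Step 4**
Reactants: 7 dimethyl (Z)-2-methoxybut-2-enedioate
Product: 8 (Z)-2,4-dimethoxy-4-oxobut-2-enoic acid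
Conditions: LiOH (1.0 equiv), THF/H2O, 0 °C; then cold 1 M HCl to pH 2
Reagents that add atoms: lithium hydroxide, [Li+].[OH-]
Why: Regioselective half-saponification, since the C4 ester is a vinylogous carbonate deactivated by the enol-ether oxygen, so one equivalent of hydroxide should attack the C1 ester on the methoxy-bearing carbon.

**Step 5**
Reactants: 8 (Z)-2,4-dimethoxy-4-oxobut-2-enoic acid
Product: 9 methyl (Z)-4-chloro-3-methoxy-4-oxobut-2-enoate
Conditions: (COCl)2, N,N-dimethylformamide (cat.), CH2Cl2, 0 °C → rt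
Reagents that add atoms: oxalyl chloride, O=C(Cl)C(=O)Cl
Why: Acid chloride formation through the chloroiminium (Vilsmeier) intermediate under cold, neutral conditions, where the trans arrangement of the two carbonyl groups prevents cyclisation to an anhydride.

**Step 6**
Reactants: 9 methyl (Z)-4-chloro-3-methoxy-4-oxobut-2-enoate
Product: 10 methyl (Z)-5-diazo-3-methoxy-4-oxopent-2-enoate
Conditions: CH2N2 (2.2 equiv), Et2O, −20 → 0 °C
Reagents that add atoms: diazomethane, C=[N+]=[N-]
Why: Arndt–Eistert-type C-acylation of diazomethane by the acid chloride, run cold with a small excess so that fast acylation outruns dipolar cycloaddition to the donor-substituted trisubstituted C=C, the second equivalent of CH2N2 taking up HCl.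

**Step 7**
Reactants: 5 tert-butyl (R)-2-{[tri(propan-2-yl)silyl]oxyethynyl}piperidine-1-carboxylate; 10 methyl (Z)-5-diazo-3-methoxy-4-oxopent-2-enoate
Product: 15 methyl 3-[(R)-1-(tert-butoxycarbonyl)piperidin-2-yl]-2-hydroxy-6-methoxy-4-[tri(propan-2-yl)silyloxy]benzoate, via vinylketene 11 (not isolated), via vinylcyclobutenone 12 (not isolated), via dienylketene 13 (not isolated), via cyclohexadienone 14 (not isolated)
Conditions: hν (254 nm), ClCH2CH2Cl, rt; then 80 °C
Reagents that add atoms: none
Why: Irradiation expels N2 from 10 and Wolff rearrangement (vinyl shift) gives vinylketene 11, whose ketene carbon is attacked by the piperidine-bearing carbon of 5 in a [2+2] cycloaddition to vinylcyclobutenone 12; heating opens 12 by four-electron electrocyclic cleavage to dienylketene 13, which closes to dienone 14 and tautomerises to phenol 15. This is the Danheiser benzannulation in its diazo ketone (photo-Wolff) form, the known route from unsaturated diazo ketones and siloxyalkynes to resorcinol monosilyl ethers. Ring A is closed by a thermal six-electron (disrotatory) electrocyclisation of the dienylketene that forms C8a–C4a, after C8–C8a and C7–C6 were made in the [2+2] event. No lasting stereocentre is created, because the sp3 ring carbons of 12 and 14 are erased on ring opening and aromatisation, and the piperidine C2 centre is a spectator under these neutral conditions. The selectivity needed is the regiochemistry of the ketene–alkyne union, secured by the O-silyl polarisation of 5 (the carbon remote from oxygen is the nucleophile and bonds to the ketene carbonyl carbon), which puts the piperidine between OH and OSi(i-Pr)3; the trans relation of ester and acyl group in 10 keeps the ester pointing outward at the terminus of 13, so the ring closure should be unhindered.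

**Step 8**
Reactants: 15 methyl 3-[(R)-1-(tert-butoxycarbonyl)piperidin-2-yl]-2-hydroxy-6-methoxy-4-[tri(propan-2-yl)silyloxy]benzoate; 16 acetophenone
Product: 18 tert-butyl (R)-2-{2-hydroxy-4-methoxy-3-(3-oxo-3-phenylpropanoyl)-6-[tri(propan-2-yl)silyloxy]phenyl}piperidine-1-carboxylate, via lithium enolate 17 (not isolated)
Conditions: PhCOCH3 (3 equiv), LiN(SiMe3)2 (4 equiv), THF, −78 °C → rt; then 1 M HCl, 0 °C
Reagents that add atoms: none
Why: Crossed Claisen condensation in which excess enolate 17 attacks the lithium-chelated salicylate ester (the phenol is deprotonated first) and deprotonation of the 1,3-diketone drives the equilibrium, while carbamate and aryl silyl ether are inert to the amide base.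

**Step 9**
Reactants: 18 tert-butyl (R)-2-{2-hydroxy-4-methoxy-3-(3-oxo-3-phenylpropanoyl)-6-[tri(propan-2-yl)silyloxy]phenyl}piperidine-1-carboxylate
Product: 19 5-methoxy-2-phenyl-8-[(R)-piperidin-2-yl]-7-[tri(propan-2-yl)silyloxy]-4H-chromen-4-one
Conditions: HCl (4 M in dioxane), rt; then aq NaHCO3
Reagents that add atoms: none
Why: Anhydrous HCl cleaves the Boc group and catalyses attack of the phenol on the benzoyl carbonyl and dehydration of the hemiketal (acid cyclodehydration of an o-hydroxyaryl 1,3-diketone to the 4-pyranone), conditions the hindered aryl silyl ether should survive.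

**Step 10**
Reactants: 19 5-methoxy-2-phenyl-8-[(R)-piperidin-2-yl]-7-[tri(propan-2-yl)silyloxy]-4H-chromen-4-one
Product: 20 5-methoxy-8-[(R)-1-methylpiperidin-2-yl]-2-phenyl-7-[tri(propan-2-yl)silyloxy]-4H-chromen-4-one
Conditions: aq HCHO, NaBH(OAc)3, ClCH2CH2Cl, rt; then aq NaHCO3
Reagents that add atoms: formaldehyde, C=O
Why: Reductive amination, in which the secondary amine and formaldehyde form an iminium ion that NaBH(OAc)3 reduces selectively, leaving the chromone carbonyl and the silyl ether untouched.

**Step 11**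
Reactants: 20 5-methoxy-8-[(R)-1-methylpiperidin-2-yl]-2-phenyl-7-[tri(propan-2-yl)silyloxy]-4H-chromen-4-one
Product: 21 7-hydroxy-5-methoxy-8-[(R)-1-methylpiperidin-2-yl]-2-phenyl-4H-chromen-4-one
Conditions: Bu4NF, THF, 0 °C; then AcOH (1 equiv)
Reagents that add atoms: none
Why: Fluoride-induced cleavage of the aryl O–Si bond (strong Si–F bond, phenoxide leaving group) should release the C7 phenol without affecting the rest of the flavone.

**Compound list**
1 | (R)-1-(tert-butoxycarbonyl)piperidine-2-carboxylic acid (Boc-D-pipecolic acid) | OC(=O)[C@H]1CCCCN1C(=O)OC(C)(C)C | starting material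
2 | 1-tert-butyl 2-methyl (R)-piperidine-1,2-dicarboxylate | COC(=O)[C@H]1CCCCN1C(=O)OC(C)(C)C | intermediate
3 | lithium 2,2-dibromo-1-[(R)-1-(tert-butoxycarbonyl)piperidin-2-yl]ethen-1-olate | [Li+].[O-]C(=C(Br)Br)[C@H]1CCCCN1C(=O)OC(C)(C)C | intermediate
4 | lithium 2-[(R)-1-(tert-butoxycarbonyl)piperidin-2-yl]ethyn-1-olate | [Li+].[O-]C#C[C@H]1CCCCN1C(=O)OC(C)(C)C | intermediate
5 | tert-butyl (R)-2-{[tri(propan-2-yl)silyl]oxyethynyl}piperidine-1-carboxylate | CC(C)[Si](OC#C[C@H]1CCCCN1C(=O)OC(C)(C)C)(C(C)C)C(C)C | intermediate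
6 | dimethyl but-2-ynedioate (dimethyl acetylenedicarboxylate) | COC(=O)C#CC(=O)OC | starting material
7 | dimethyl (Z)-2-methoxybut-2-enedioate | COC(=O)/C=C(OC)/C(=O)OC | intermediate
8 | (Z)-2,4-dimethoxy-4-oxobut-2-enoic acid | COC(=O)/C=C(OC)/C(=O)O | intermediate
9 | methyl (Z)-4-chloro-3-methoxy-4-oxobut-2-enoate | COC(=O)/C=C(OC)/C(=O)Cl | intermediate
10 | methyl (Z)-5-diazo-3-methoxy-4-oxopent-2-enoate | COC(=O)/C=C(OC)/C(=O)C=[N+]=[N-] | intermediate
11 | methyl (Z)-3-methoxy-5-oxopenta-2,4-dienoate | COC(=O)/C=C(OC)/C=C=O | intermediate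
12 | tert-butyl (2R)-2-{3-[(Z)-1,3-dimethoxy-3-oxoprop-1-en-1-yl]-4-oxo-2-[tri(propan-2-yl)silyloxy]cyclobut-1-en-1-yl}piperidine-1-carboxylate (both epimers at the ring CH) | O=C1C([C@H]2CCCCN2C(=O)OC(C)(C)C)=C(O[Si](C(C)C)(C(C)C)C(C)C)C1/C(OC)=C/C(=O)OC | intermediate
13 | methyl (2Z,4E)-6-[(R)-1-(tert-butoxycarbonyl)piperidin-2-yl]-3-methoxy-7-oxo-5-[tri(propan-2-yl)silyloxy]hepta-2,4,6-trienoate | O=C=C([C@H]1CCCCN1C(=O)OC(C)(C)C)/C(O[Si](C(C)C)(C(C)C)C(C)C)=C\C(OC)=C\C(=O)OC | intermediate
14 | methyl 3-[(R)-1-(tert-butoxycarbonyl)piperidin-2-yl]-6-methoxy-2-oxo-4-[tri(propan-2-yl)silyloxy]cyclohexa-3,5-diene-1-carboxylate (both epimers at C1) | O=C1C([C@H]2CCCCN2C(=O)OC(C)(C)C)=C(O[Si](C(C)C)(C(C)C)C(C)C)C=C(OC)C1C(=O)OC | intermediate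
15 | methyl 3-[(R)-1-(tert-butoxycarbonyl)piperidin-2-yl]-2-hydroxy-6-methoxy-4-[tri(propan-2-yl)silyloxy]benzoate | COC(=O)c1c(OC)cc(O[Si](C(C)C)(C(C)C)C(C)C)c([C@H]2CCCCN2C(=O)OC(C)(C)C)c1O | intermediate
16 | acetophenone | CC(=O)c1ccccc1 | starting material
17 | lithium 1-phenylethen-1-olate | [Li+].[O-]C(=C)c1ccccc1 | intermediate
18 | tert-butyl (R)-2-{2-hydroxy-4-methoxy-3-(3-oxo-3-phenylpropanoyl)-6-[tri(propan-2-yl)silyloxy]phenyl}piperidine-1-carboxylate | O=C(CC(=O)c1ccccc1)c1c(OC)cc(O[Si](C(C)C)(C(C)C)C(C)C)c([C@H]2CCCCN2C(=O)OC(C)(C)C)c1O | intermediate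
19 | 5-methoxy-2-phenyl-8-[(R)-piperidin-2-yl]-7-[tri(propan-2-yl)silyloxy]-4H-chromen-4-one | COc1cc(O[Si](C(C)C)(C(C)C)C(C)C)c([C@H]2CCCCN2)c2oc(-c3ccccc3)cc(=O)c12 | intermediate
20 | 5-methoxy-8-[(R)-1-methylpiperidin-2-yl]-2-phenyl-7-[tri(propan-2-yl)silyloxy]-4H-chromen-4-one | COc1cc(O[Si](C(C)C)(C(C)C)C(C)C)c([C@H]2CCCCN2C)c2oc(-c3ccccc3)cc(=O)c12 | intermediate
21 | 7-hydroxy-5-methoxy-8-[(R)-1-methylpiperidin-2-yl]-2-phenyl-4H-chromen-4-one | COc1cc(O)c([C@H]2CCCCN2C)c2oc(-c3ccccc3)cc(=O)c12 | target

**Totals**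
Total step count: 11. Longest linear sequence: 9 steps (steps 3 to 11, from dimethyl but-2-ynedioate); the piperidine branch joins after 2 steps.

**Steps most likely to fail**

1. Step 7. Capture of the short-lived vinylketene by the α-branched, carbamate-shielded alkyne may be slower than ketene dimerisation and secondary photolysis of the diazo ketone and of the phenol product. The fallback sets out from siloxyalkyne 5 and returns at phenol 15, generating the ketene thermally by dehydrochlorination and keeping its concentration low without light. Commercial dimethyl 3-oxopentanedioate is O-methylated with HC(OMe)3 and catalytic H2SO4 in MeOH to dimethyl (E)-3-methoxypent-2-enedioate F1. One equivalent of LiOH should cleave the non-conjugated ester to (E)-3,5-dimethoxy-5-oxopent-3-enoic acid F2, and oxalyl chloride converts this into methyl (E)-5-chloro-3-methoxy-5-oxopent-2-enoate F3. Slow addition of F3 to 5 and Et3N in toluene (rt → 80 °C) should release methyl (E)-3-methoxy-5-oxopenta-2,4-dienoate F4, the geometric isomer of 11. This would add to 5 to give the ester-inward vinylcyclobutenone tert-butyl (2R)-2-{3-[(E)-1,3-dimethoxy-3-oxoprop-1-en-1-yl]-4-oxo-2-[tri(propan-2-yl)silyloxy]cyclobut-1-en-1-yl}piperidine-1-carboxylate F5, which opens to the dienylketene methyl (2E,4E)-6-[(R)-1-(tert-butoxycarbonyl)piperidin-2-yl]-3-methoxy-7-oxo-5-[tri(propan-2-yl)silyloxy]hepta-2,4,6-trienoate F6. Ring closure of F6 (expected to need longer heating because the ester points inward) leads to dienone 14 and phenol 15.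

2. Step 6. Dipolar cycloaddition of diazomethane to the electron-poor C=C of the acid chloride or of the diazo ketone may compete with C-acylation and consume the material as pyrazolines. The fallback sets out from acid chloride 9 and returns at diazo ketone 10, replacing acylation of diazomethane by diazo transfer. Coupling of 9 with MeZnCl and catalytic Pd(PPh3)4 in THF at 0 °C should give methyl (Z)-3-methoxy-4-oxopent-2-enoate F7. Its kinetic enolate (LiN(SiMe3)2, THF, −78 °C) is trifluoroacetylated with CF3CO2CH2CF3 to methyl (Z)-7,7,7-trifluoro-3-methoxy-4,6-dioxohept-2-enoate F8. Treating crude F8 with MeSO2N3, Et3N and water in MeCN should transfer the diazo group with loss of the trifluoroacetyl group, giving 10.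

3. Step 8. Deprotonation of the phenol deactivates the doubly ortho-substituted ester, so attack of the ketone enolate may stall while the enolate self-condenses. The fallback sets out from phenol 15 and returns at flavone 19, using a smaller carbanion and building C2 from benzaldehyde. Excess LiCH2S(O)CH3 (from Me2SO and n-BuLi, THF, −78 → 0 °C) should convert 15 into the β-ketosulfoxide tert-butyl (2R)-2-{2-hydroxy-4-methoxy-3-[2-(methylsulfinyl)acetyl]-6-[tri(propan-2-yl)silyloxy]phenyl}piperidine-1-carboxylate F9. Heating F9 with benzaldehyde and catalytic piperidine in toluene should bring about Knoevenagel condensation and oxa-Michael closure to tert-butyl (2R)-2-{5-methoxy-3-(methylsulfinyl)-4-oxo-2-phenyl-7-[tri(propan-2-yl)silyloxy]-3,4-dihydro-2H-chromen-8-yl}piperidine-1-carboxylate F10. Thermal syn elimination of the sulfoxide from F10 gives tert-butyl (R)-2-{5-methoxy-4-oxo-2-phenyl-7-[tri(propan-2-yl)silyloxy]-4H-chromen-8-yl}piperidine-1-carboxylate F11, and HCl in dioxane then removes the Boc group to give 19.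

**Further compounds**
F1 | step 7 | dimethyl (E)-3-methoxypent-2-enedioate | COC(=O)/C=C(/OC)CC(=O)OC
F2 | step 7 | (E)-3,5-dimethoxy-5-oxopent-3-enoic acid | COC(=O)/C=C(/OC)CC(=O)O
F3 | step 7 | methyl (E)-5-chloro-3-methoxy-5-oxopent-2-enoate | COC(=O)/C=C(/OC)CC(=O)Cl
F4 | step 7 | methyl (E)-3-methoxy-5-oxopenta-2,4-dienoate | COC(=O)/C=C(/OC)C=C=O
F5 | step 7 | tert-butyl (2R)-2-{3-[(E)-1,3-dimethoxy-3-oxoprop-1-en-1-yl]-4-oxo-2-[tri(propan-2-yl)silyloxy]cyclobut-1-en-1-yl}piperidine-1-carboxylate | O=C1C([C@H]2CCCCN2C(=O)OC(C)(C)C)=C(O[Si](C(C)C)(C(C)C)C(C)C)C1/C(OC)=C\C(=O)OC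
F6 | step 7 | methyl (2E,4E)-6-[(R)-1-(tert-butoxycarbonyl)piperidin-2-yl]-3-methoxy-7-oxo-5-[tri(propan-2-yl)silyloxy]hepta-2,4,6-trienoate | O=C=C([C@H]1CCCCN1C(=O)OC(C)(C)C)/C(O[Si](C(C)C)(C(C)C)C(C)C)=C\C(OC)=C/C(=O)OC
F7 | step 6 | methyl (Z)-3-methoxy-4-oxopent-2-enoate | COC(=O)/C=C(OC)/C(C)=O
F8 | step 6 | methyl (Z)-7,7,7-trifluoro-3-methoxy-4,6-dioxohept-2-enoate | COC(=O)/C=C(OC)/C(=O)CC(=O)C(F)(F)F
F9 | step 8 | tert-butyl (2R)-2-{2-hydroxy-4-methoxy-3-[2-(methylsulfinyl)acetyl]-6-[tri(propan-2-yl)silyloxy]phenyl}piperidine-1-carboxylate | CS(=O)CC(=O)c1c(OC)cc(O[Si](C(C)C)(C(C)C)C(C)C)c([C@H]2CCCCN2C(=O)OC(C)(C)C)c1O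
F10 | step 8 | tert-butyl (2R)-2-{5-methoxy-3-(methylsulfinyl)-4-oxo-2-phenyl-7-[tri(propan-2-yl)silyloxy]-3,4-dihydro-2H-chromen-8-yl}piperidine-1-carboxylate | COc1cc(O[Si](C(C)C)(C(C)C)C(C)C)c([C@H]2CCCCN2C(=O)OC(C)(C)C)c2OC(c3ccccc3)C(S(C)=O)C(=O)c12
F11 | step 8 | tert-butyl (R)-2-{5-methoxy-4-oxo-2-phenyl-7-[tri(propan-2-yl)silyloxy]-4H-chromen-8-yl}piperidine-1-carboxylate | COc1cc(O[Si](C(C)C)(C(C)C)C(C)C)c([C@H]2CCCCN2C(=O)OC(C)(C)C)c2oc(-c3ccccc3)cc(=O)c12
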